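3 questions stand on this flask, where Xc turns Xa into Xp, and the one that shapes the next run is what Saturday's charge should be left to give.

| setting | Monday's | Thursday's | Tuesday's | Friday's | Saturday's |
|---|---|---|---|---|---|
| Xa | 0.300 M | 0.120 M | 0.300 M | 0.450 M | 1.20 M |
| Xc | 0.0240 M | 0.0240 M | 0.0360 M | 0.0240 M | 0.0240 M |
| time |  |  |  |  | 45 min |

- Monday's run (time / min: [Xp] / M): 1.8: 0.027; 3.4: 0.043; 6.5: 0.073; 12: 0.111; 24: 0.150; 45: 0.168
- Thursday's run (time / min: [Xp] / M): 1.8: 0.009; 3.4: 0.016; 6.5: 0.029; 12: 0.044; 24: 0.056; 45: 0.063
- Tuesday's run (time / min: [Xp] / M): 1.8: 0.027; 3.4: 0.041; 6.5: 0.084; 12: 0.117; 24: 0.168; 45: 0.172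
- Friday's run (time / min: [Xp] / M): 1.8: 0.031; 3.4: 0.062; 6.5: 0.110; 12: 0.161; 24: 0.221; 45: 0.250

(standard deviation of a reading: 0.003 M)

- reaction order in [Xc] at the outset, round the charge of the Monday's run, defined at two percent of the Xa turned into Xp
- reaction order in [Xa] at the outset, round the charge of the Monday's run, defined at two percent of the Xa turned into Xp (one fixed amount of Xp, the same in the runs compared)
- Xp in the Saturday's run at 45 min, as a share of the Xa charged

- Overall: Xa -> Xp, with Xc as catalyst.
- Constant volume, constant temperature.
- An order is taken over about fifteen percent of the charge, up and down.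

At 45 min, Monday's run stands at 56.0% of its charge, Friday's at 55.6% and Thursday's at 52.5%. The scatter on Thursday's share is 2.50% of its charge, so I read no steady climb with the charge. I therefore carry one quantity, the end share: the fraction of the Xa charged that has become Xp once the curve stops rising.

Monday's last reading is a first answer, but that curve is still rising slightly. Taking it as the end, the reading at 12 min gives a pace, the pseudo-first-order rate constant, of 0.0901 min⁻¹. That pace puts the end share at 57.0%. Going round again gives a pace of 0.0873 min⁻¹ and an end share of 57.1%, and the change is smaller than the scatter of 1.00% of Monday's charge.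

At this pace, 45 min covers 98.0% of the way to the end. I leave Saturday's time and Xc as they stand and expect 56.0%, although its charge is 2.67 times larger than Friday's. For the orders, I read about 0.903 in Xa from Friday against Monday at 3.4 min, and about 0.346 in Xc from Tuesday against Monday at 6.5 min, each from one pair of readings and so a rough figure.

The forecast gives 0.4 in Xc, 1 in Xa and 55% for Saturday, one point below what I expect, and reads the plateau thus: “this looks like a reversible approach to equilibrium rather than catalyst death”.

The flask gives 0.34 in Xc, 1.0 in Xa and 56.2% for Saturday's run.

    2 Xc ⇌ Xc2, settled at all times (1060 M⁻¹)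
    Xc + Xa → Xp + Xc (9.420 M⁻¹ min⁻¹)
    Xa → L (0.03528 min⁻¹)
    Xa → Xp (0.01824 min⁻¹)

Saturday's run lands just below the end share of 57.1%. The same share and pace put Thursday's run at half its charge after 23.9 min, and the flask gives 24.5 min. Saturday's run falls short of its whole charge because of the reaction of Xa to L: without that reaction it reaches 88.4% instead of 56.2%, and that reaction accounts for 73% of what is missing.

(The numbers in the tables stem from a simulated flask from invented constants, and the scatter is random.)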